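The plan rests on the O1–C5 bond of the tetrahydrofuran ring (O1, C2–C5). C5 is a benzylic carbon whose guaiacyl ring is trans to the C4 methyl, and C2/C3 is a cis aryl/methyl pair that would be lost if C2 ionised. A free phenol on the C5 aryl against an ether on the C2 aryl lets an oxidant address C5 alone.
31 <= phenol 25: the (1S,2S) arm goes on last (Mitsunobu with (R)-lactate, Weinreb amide, aryl Grignard, Felkin–Anh reduction), then the silyl ether of the (1R,2R) arm is removed.
25 <= open-chain phenol 23: Ag2O oxidises the unfunctionalised C5 to p-quinone methide 24 and the C2 hydroxyl adds to it. This is the only ring formed in the route; all four benzene rings are bought.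
23 <= arm aldehyde 10: Evans syn aldol (C2, C3), benzyl ketone, methylenation, hydroxyl-directed hydrogenation of the 1,1-disubstituted alkene (C4), debenzylation.
10 <= 4-bromoguaiacol 1, (S)-lactate 2 and aryl Grignard 5 by the same arm chemistry, then silylation and formylation.

Key step: step 16

Abbreviations: ArA = 4-{[(1R,2R)-1-(tert-butyldimethylsilyloxy)-1-(3,4-dimethoxyphenyl)propan-2-yl]oxy}-3-methoxyphenyl; ArB = 4-benzyloxy-3-methoxyphenyl. Locants O1, C2 (bears ArA), C3, C4, C5 are those of the tetrahydrofuran ring and are also used for the open-chain compounds.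
Assumption: 5 (THF solution), 16 and both lactate esters are taken as commercial. The (1R,2R) arm is built from lactate and not by O-arylation of a monosilylated 1,2-diol, because an alkoxide next to a silyl ether would let the silyl group migrate.

Step 1
Reactants: 1 4-bromo-2-methoxyphenol; 2 ethyl (S)-lactate
Product: 3 ethyl (2R)-2-(4-bromo-2-methoxyphenoxy)propanoate
Conditions: PPh3, DIAD, THF, 0 °C to rt
Reagents that add atoms: none
Why: Mitsunobu etherification, in which the acidic phenol displaces the activated lactate hydroxyl by SN2 with inversion, so that (S)-lactate should give the (R)-aryloxy centre of the arm.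

Step 2
Reactants: 3 ethyl (2R)-2-(4-bromo-2-methoxyphenoxy)propanoate
Product: 4 (2R)-2-(4-bromo-2-methoxyphenoxy)-N-methoxy-N-methylpropanamide
Conditions: MeNH(OMe)·HCl, iPrMgCl, THF, −20 °C
Reagents that add atoms: N,O-dimethylhydroxylamine hydrochloride, CNOC.Cl
Why: Weinreb amide formation with the magnesium amide made in the flask is fast at low temperature, which should leave the α-aryloxy stereocentre and the electron-rich aryl bromide untouched.

Step 3
Reactants: 4 (2R)-2-(4-bromo-2-methoxyphenoxy)-N-methoxy-N-methylpropanamide; 5 3,4-dimethoxyphenylmagnesium bromide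
Product: 6 (2R)-2-(4-bromo-2-methoxyphenoxy)-1-(3,4-dimethoxyphenyl)propan-1-one
Conditions: THF, −78 to 0 °C; cold aq NH4Cl
Reagents that add atoms: none
Why: Weinreb ketone synthesis, in which the chelated adduct holds until the quench, so there is no over-addition and the epimerisable ketone never meets the basic Grignard reagent.

Step 4
Reactants: 6 (2R)-2-(4-bromo-2-methoxyphenoxy)-1-(3,4-dimethoxyphenyl)propan-1-one
Product: 7 threo alcohol (1R,2R)-2-(4-bromo-2-methoxyphenoxy)-1-(3,4-dimethoxyphenyl)propan-1-ol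
Conditions: Bu4NBH4, CH2Cl2/MeOH, −78 to −20 °C
Reagents that add atoms: none
Why: Polar Felkin–Anh reduction, in which the non-chelating ammonium counter-ion lets the aryloxy group stand anti to the incoming hydride, which should set the (1R) carbinol syn (threo) to the (2R) centre.

Step 5
Reactants: 7 threo alcohol (1R,2R)-2-(4-bromo-2-methoxyphenoxy)-1-(3,4-dimethoxyphenyl)propan-1-ol
Product: 8 TBS ether ArA–Br
Conditions: TBSCl, imidazole, DMF, rt
Reagents that add atoms: tert-butyldimethylsilyl chloride, CC(C)(C)[Si](C)(C)Cl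
Why: Imidazole-promoted silylation masks the benzylic alcohol without touching either stereocentre, and the ether withstands the organometallic, boron, aluminium and titanium reagents that follow.

Step 6
Reactants: 8 TBS ether ArA–Br
Product: 10 arm aldehyde ArA–CHO, via aryllithium 9 (not isolated)
Conditions: n-BuLi, THF, −78 °C; DMF, −78 to 0 °C; aq NH4Cl
Reagents that add atoms: N,N-dimethylformamide, CN(C)C=O
Why: Bromine–lithium exchange is faster than any deprotonation at −78 °C, and formylation of the aryllithium with DMF gives the aldehyde para to the arm oxygen.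

Step 7
Reactants: 10 arm aldehyde ArA–CHO; 11 (S)-4-benzyl-3-propionyloxazolidin-2-one
Product: 13 syn aldol adduct (4S)-4-benzyl-3-[(2S,3S)-3-ArA-3-hydroxy-2-methylpropanoyl]oxazolidin-2-one, via Z-boron enolate 12 (not isolated)
Conditions: 11, Bu2BOTf, Et3N, CH2Cl2, 0 °C; 10, −78 to 0 °C; H2O2, MeOH, pH 7 buffer (KH2PO4/K2HPO4), 0 °C
Reagents that add atoms: none
Why: Evans syn aldol, in which the Z-boron enolate reacts through a Zimmerman–Traxler chair on the face left open by the benzyl group of the (S)-auxiliary, which should set the (S) carbinol C2 and the neighbouring methyl centre C3 1,2-syn, the later 2,3-cis pair.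

Step 8
Reactants: 13 syn aldol adduct
Product: 14 (2S,3S)-3-ArA-3-hydroxy-N-methoxy-N,2-dimethylpropanamide
Conditions: MeNH(OMe)·HCl, AlMe3, CH2Cl2, −10 to 0 °C; aq potassium sodium tartrate
Reagents that add atoms: N,O-dimethylhydroxylamine hydrochloride, CNOC.Cl
Why: Aluminium amide transamination attacks the exocyclic carbonyl, helped by the free β-hydroxyl, and releases the auxiliary without retro-aldol cleavage or epimerisation at C3.

Step 9
Reactants: 14 (2S,3S)-3-ArA-3-hydroxy-N-methoxy-N,2-dimethylpropanamide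
Product: 15 (2S,3S)-3-ArA-N-methoxy-N,2-dimethyl-3-(triethylsilyloxy)propanamide
Conditions: TESCl, imidazole, CH2Cl2, 0 °C to rt
Reagents that add atoms: chlorotriethylsilane, CC[Si](Cl)(CC)CC
Why: Silylation blocks retro-aldol cleavage in the next two steps, and a triethylsilyl ether can later be removed in the presence of the TBS ether of the arm.

Step 10
Reactants: 16 4-benzyloxy-3-methoxybenzyl alcohol
Product: 17 4-benzyloxy-3-methoxybenzyl chloride
Conditions: SOCl2, CH2Cl2, 0 °C
Reagents that add atoms: thionyl chloride, O=S(Cl)Cl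
Why: Chlorination of an electron-rich benzylic alcohol with thionyl chloride is fast at 0 °C, and the chloride is used at once.

Step 11
Reactants: 17 4-benzyloxy-3-methoxybenzyl chloride; 15 (2S,3S)-3-ArA-N-methoxy-N,2-dimethyl-3-(triethylsilyloxy)propanamide
Product: 19 benzyl ketone (3S,4S)-4-ArA-1-ArB-3-methyl-4-(triethylsilyloxy)butan-2-one, via benzylmagnesium chloride 18 (not isolated)
Conditions: 17, Mg turnings (excess), THF (dilute), 0 °C; then 15, −20 to 0 °C; aq NH4Cl
Reagents that add atoms: none
Why: Grignard formation under dilution with excess magnesium limits Wurtz coupling, and the Weinreb ketone synthesis stops at the ketone, which forms the C4–C5 bond and is set free only at the quench.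

Step 12
Reactants: 19 benzyl ketone
Product: 20 alkene (1S,2R)-1-ArA-3-(ArB-methyl)-2-methylbut-3-en-1-yl triethylsilyl ether
Conditions: Cp2TiMe2, toluene, 70 °C, dark
Reagents that add atoms: dimethyltitanocene Cp2TiMe2, [CH3-].[CH3-].[Ti+4].c1cc[cH-]c1.c1cc[cH-]c1
Why: Petasis methylenation, in which the titanium methylidene formed on heating takes the ketone through an oxatitanacyclobutane to the 1,1-disubstituted alkene; the reagent is not basic, so the readily enolised ketone, C3 and the β-silyloxy group should be left alone.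

Step 13
Reactants: 20 alkene triethylsilyl ether
Product: 21 homoallylic alcohol (1S,2R)-1-ArA-3-(ArB-methyl)-2-methylbut-3-en-1-ol
Conditions: HF·pyridine, pyridine, THF, 0 °C
Reagents that add atoms: none
Why: Selective desilylation, since pyridine-buffered HF cleaves the less hindered triethylsilyl ether much faster than the TBS ether and the weakly acidic medium should not ionise the benzylic C2–O bond.

Step 14
Reactants: 21 homoallylic alcohol
Product: 22 (1S,2R,3S)-1-ArA-4-ArB-2,3-dimethylbutan-1-ol
Conditions: [Rh(nbd)(dppb)]BF4 (cat.; nbd = norbornadiene, dppb = 1,4-bis(diphenylphosphino)butane), H2 (70 bar), CH2Cl2, rt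
Reagents that add atoms: none
Why: Hydroxyl-directed homogeneous hydrogenation, in which the C2 hydroxyl binds the cationic rhodium and H2 arrives on its side of the alkene; in the favoured chelate C3–H faces the CH2ArB branch (least A(1,2) strain), the C3 methyl lies over the =CH2 terminus and ArA is anti to C4, which should set (3S) at C4, the later 3,4-trans methyl pair, while high pressure outruns double-bond migration.

Step 15
Reactants: 22 (1S,2R,3S)-1-ArA-4-ArB-2,3-dimethylbutan-1-ol
Product: 23 (1S,2R,3S)-1-ArA-4-(4-hydroxy-3-methoxyphenyl)-2,3-dimethylbutan-1-ol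
Conditions: H2 (1 atm), Pd/C, EtOAc, rt
Reagents that add atoms: none
Why: Catalytic hydrogenolysis cleaves the aryl benzyl ether quickly under neutral conditions, before the secondary benzylic alcohol at C2 or the benzylic silyl ether of the arm is touched, and frees the one phenol that the key step needs.

Step 16
Reactants: 23 (1S,2R,3S)-1-ArA-4-(4-hydroxy-3-methoxyphenyl)-2,3-dimethylbutan-1-ol
Product: 25 (2S,3R,4R,5R)-2-ArA-5-(4-hydroxy-3-methoxyphenyl)-3,4-dimethyltetrahydrofuran, via p-quinone methide 24 (not isolated)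
Conditions: Ag2O (1.2 equiv), 4 Å molecular sieves, CH2Cl2 (0.005 M), rt, dark
Reagents that add atoms: none
Why: Ag2O removes two electrons and two protons from the only free phenol (phenoxyl radical, then loss of one C5 hydrogen) to give p-quinone methide 24, whose exocyclic carbon is C5, and the C2 hydroxyl then adds to that carbon, restoring the aromatic ring and forming O1–C5. The closest known reaction type is the silver oxide oxidation of 4-alkylguaiacols to p-quinone methides followed by capture with an internal alcohol. The tetrahydrofuran ring closes in the 5-exo-trig mode (oxa-1,6-addition, the C5=C(ipso) bond staying outside the new ring). The new centre C5 is controlled by A(1,3) strain in 24: C4–H lies in the plane of the quinone methide next to the ring C–H, C3 with its tethered oxygen stands on one face and the C4 methyl on the other, so the aryl group should end up trans to the C4 methyl, (5R), which is also the more stable epimer. The step needs site selectivity between C5 and the other benzylic carbons (C2 and the silyloxy carbon of the arm), and this is secured because their aryl rings are fully etherified and cannot become quinone methides, while the neutral medium leaves the C2–O bond and hence the 2,3-cis pair untouched. High dilution, molecular sieves and a small excess of oxidant are meant to hold back phenoxyl coupling, capture by water and re-oxidation of 25.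

Step 17
Reactants: 25 core phenol; 26 methyl (R)-lactate
Product: 27 methyl (2S)-2-{4-[(2R,3R,4R,5S)-5-ArA-3,4-dimethyltetrahydrofuran-2-yl]-2-methoxyphenoxy}propanoate
Conditions: PPh3, DIAD, THF, 0 °C to rt
Reagents that add atoms: none
Why: Mitsunobu etherification with SN2 inversion turns (R)-lactate into the (S)-aryloxy centre of the second arm under neutral conditions that leave the tetrahydrofuran untouched.

Step 18
Reactants: 27 methyl ester
Product: 28 the corresponding (2S)-N-methoxy-N-methylpropanamide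
Conditions: MeNH(OMe)·HCl, iPrMgCl, THF, −20 °C
Reagents that add atoms: N,O-dimethylhydroxylamine hydrochloride, CNOC.Cl
Why: Weinreb amide formation with the magnesium amide, as in step 2, is fast enough at low temperature to keep the α-aryloxy centre intact.

Step 19
Reactants: 28 Weinreb amide; 5 3,4-dimethoxyphenylmagnesium bromide
Product: 29 (2S)-2-aryloxy-1-(3,4-dimethoxyphenyl)propan-1-one on the C5 aryl of the core
Conditions: THF, −78 to 0 °C; cold aq NH4Cl
Reagents that add atoms: none
Why: Weinreb ketone synthesis, as in step 3, gives the ketone only at the quench, which avoids over-addition and base-induced epimerisation.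

Step 20
Reactants: 29 ketone
Product: 30 mono-TBS ether of the target with the (1S,2S) arm complete
Conditions: Bu4NBH4, CH2Cl2/MeOH, −78 to −20 °C
Reagents that add atoms: none
Why: Polar Felkin–Anh reduction without a chelating cation, the mirror image of step 4, should set the (1S) carbinol syn (threo) to the (2S) centre.

Step 21
Reactants: 30 mono-TBS ether
Product: 31 target CNP0116650.16
Conditions: TBAF, THF, 0 °C to rt
Reagents that add atoms: none
Why: Fluoride-induced desilylation is non-acidic, so none of the four benzylic C–O bonds can ionise and all eight stereocentres are kept.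

Compound list
1 | 4-bromo-2-methoxyphenol | COc1cc(Br)ccc1O | starting material
2 | ethyl (S)-lactate | C[C@H](O)C(=O)OCC | starting material
3 | ethyl (2R)-2-(4-bromo-2-methoxyphenoxy)propanoate | CCOC(=O)[C@@H](C)Oc1ccc(Br)cc1OC | intermediate
4 | (2R)-2-(4-bromo-2-methoxyphenoxy)-N-methoxy-N-methylpropanamide | CON(C)C(=O)[C@@H](C)Oc1ccc(Br)cc1OC | intermediate
5 | 3,4-dimethoxyphenylmagnesium bromide | COc1ccc([Mg]Br)cc1OC | starting material
6 | (2R)-2-(4-bromo-2-methoxyphenoxy)-1-(3,4-dimethoxyphenyl)propan-1-one | COc1ccc(C(=O)[C@@H](C)Oc2ccc(Br)cc2OC)cc1OC | intermediate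
7 | (1R,2R)-2-(4-bromo-2-methoxyphenoxy)-1-(3,4-dimethoxyphenyl)propan-1-ol (threo) | COc1ccc([C@@H](O)[C@@H](C)Oc2ccc(Br)cc2OC)cc1OC | intermediate
8 | TBS ether of 7 (ArA–Br) | COc1ccc([C@@H](O[Si](C)(C)C(C)(C)C)[C@@H](C)Oc2ccc(Br)cc2OC)cc1OC | intermediate
9 | aryllithium ArA–Li | COc1ccc([C@@H](O[Si](C)(C)C(C)(C)C)[C@@H](C)Oc2ccc([Li])cc2OC)cc1OC | intermediate
10 | arm aldehyde 4-{[(1R,2R)-1-(tert-butyldimethylsilyloxy)-1-(3,4-dimethoxyphenyl)propan-2-yl]oxy}-3-methoxybenzaldehyde | COc1ccc([C@@H](O[Si](C)(C)C(C)(C)C)[C@@H](C)Oc2ccc(C=O)cc2OC)cc1OC | intermediate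
11 | (S)-4-benzyl-3-propionyloxazolidin-2-one | CCC(=O)N1[C@@H](Cc2ccccc2)COC1=O | starting material
12 | dibutylboron (Z)-enolate of 11 | C/C=C(\OB(CCCC)CCCC)N1[C@@H](Cc2ccccc2)COC1=O | intermediate
13 | (4S)-4-benzyl-3-[(2S,3S)-3-ArA-3-hydroxy-2-methylpropanoyl]oxazolidin-2-one | COc1ccc([C@@H](O[Si](C)(C)C(C)(C)C)[C@@H](C)Oc2ccc([C@@H](O)[C@H](C)C(=O)N3[C@@H](Cc4ccccc4)COC3=O)cc2OC)cc1OC | intermediate
14 | (2S,3S)-3-ArA-3-hydroxy-N-methoxy-N,2-dimethylpropanamide | COc1ccc([C@@H](O[Si](C)(C)C(C)(C)C)[C@@H](C)Oc2ccc([C@@H](O)[C@H](C)C(=O)N(C)OC)cc2OC)cc1OC | intermediate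
15 | (2S,3S)-3-ArA-N-methoxy-N,2-dimethyl-3-(triethylsilyloxy)propanamide | COc1ccc([C@@H](O[Si](C)(C)C(C)(C)C)[C@@H](C)Oc2ccc([C@@H](O[Si](CC)(CC)CC)[C@H](C)C(=O)N(C)OC)cc2OC)cc1OC | intermediate
16 | 4-benzyloxy-3-methoxybenzyl alcohol | COc1cc(CO)ccc1OCc1ccccc1 | starting material
17 | 4-benzyloxy-3-methoxybenzyl chloride | COc1cc(CCl)ccc1OCc1ccccc1 | intermediate
18 | 4-benzyloxy-3-methoxybenzylmagnesium chloride | COc1cc(C[Mg]Cl)ccc1OCc1ccccc1 | intermediate
19 | (3S,4S)-4-ArA-1-ArB-3-methyl-4-(triethylsilyloxy)butan-2-one | COc1ccc([C@@H](O[Si](C)(C)C(C)(C)C)[C@@H](C)Oc2ccc([C@@H](O[Si](CC)(CC)CC)[C@H](C)C(=O)Cc3ccc(OCc4ccccc4)c(OC)c3)cc2OC)cc1OC | intermediate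
20 | (1S,2R)-1-ArA-3-(ArB-methyl)-2-methylbut-3-en-1-yl triethylsilyl ether | COc1ccc([C@@H](O[Si](C)(C)C(C)(C)C)[C@@H](C)Oc2ccc([C@@H](O[Si](CC)(CC)CC)[C@H](C)C(=C)Cc3ccc(OCc4ccccc4)c(OC)c3)cc2OC)cc1OC | intermediate
21 | (1S,2R)-1-ArA-3-(ArB-methyl)-2-methylbut-3-en-1-ol | COc1ccc([C@@H](O[Si](C)(C)C(C)(C)C)[C@@H](C)Oc2ccc([C@@H](O)[C@H](C)C(=C)Cc3ccc(OCc4ccccc4)c(OC)c3)cc2OC)cc1OC | intermediate
22 | (1S,2R,3S)-1-ArA-4-ArB-2,3-dimethylbutan-1-ol | COc1ccc([C@@H](O[Si](C)(C)C(C)(C)C)[C@@H](C)Oc2ccc([C@@H](O)[C@H](C)[C@@H](C)Cc3ccc(OCc4ccccc4)c(OC)c3)cc2OC)cc1OC | intermediate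
23 | (1S,2R,3S)-1-ArA-4-(4-hydroxy-3-methoxyphenyl)-2,3-dimethylbutan-1-ol; hydroxyl and both methyls lie on one side of the zigzag chain, which maps onto 2,3-cis-3,4-trans in the ring | COc1ccc([C@@H](O[Si](C)(C)C(C)(C)C)[C@@H](C)Oc2ccc([C@@H](O)[C@H](C)[C@@H](C)Cc3ccc(O)c(OC)c3)cc2OC)cc1OC | intermediate
24 | p-quinone methide of 23 (exocyclic C5=C bond, geometry relative to the methoxy group open, both forms converge) | COc1ccc([C@@H](O[Si](C)(C)C(C)(C)C)[C@@H](C)Oc2ccc([C@@H](O)[C@H](C)[C@@H](C)C=C3C=CC(=O)C(OC)=C3)cc2OC)cc1OC | intermediate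
25 | (2S,3R,4R,5R)-2-ArA-5-(4-hydroxy-3-methoxyphenyl)-3,4-dimethyltetrahydrofuran (2,3-cis-3,4-trans-4,5-trans) | COc1ccc([C@@H](O[Si](C)(C)C(C)(C)C)[C@@H](C)Oc2ccc([C@H]3O[C@@H](c4ccc(O)c(OC)c4)[C@H](C)[C@H]3C)cc2OC)cc1OC | intermediate
26 | methyl (R)-lactate | C[C@@H](O)C(=O)OC | starting material
27 | methyl (2S)-2-aryloxypropanoate of 25 | COc1ccc([C@@H](O[Si](C)(C)C(C)(C)C)[C@@H](C)Oc2ccc([C@H]3O[C@@H](c4ccc(O[C@@H](C)C(=O)OC)c(OC)c4)[C@H](C)[C@H]3C)cc2OC)cc1OC | intermediate
28 | (2S)-Weinreb amide from 27 | COc1ccc([C@@H](O[Si](C)(C)C(C)(C)C)[C@@H](C)Oc2ccc([C@H]3O[C@@H](c4ccc(O[C@@H](C)C(=O)N(C)OC)c(OC)c4)[C@H](C)[C@H]3C)cc2OC)cc1OC | intermediate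
29 | (2S)-α-aryloxy 3,4-dimethoxyphenyl ketone from 28 | COc1ccc([C@@H](O[Si](C)(C)C(C)(C)C)[C@@H](C)Oc2ccc([C@H]3O[C@@H](c4ccc(O[C@@H](C)C(=O)c5ccc(OC)c(OC)c5)c(OC)c4)[C@H](C)[C@H]3C)cc2OC)cc1OC | intermediate
30 | mono-TBS ether of the target, (1S,2S) arm free and (1R,2R) arm silylated | COc1ccc([C@@H](O[Si](C)(C)C(C)(C)C)[C@@H](C)Oc2ccc([C@H]3O[C@@H](c4ccc(O[C@@H](C)[C@@H](O)c5ccc(OC)c(OC)c5)c(OC)c4)[C@H](C)[C@H]3C)cc2OC)cc1OC | intermediate
31 | CNP0116650.16, (2S,3R,4R,5R)-tetrahydrofuran with the (1R,2R) arm on the C2 aryl and the (1S,2S) arm on the C5 aryl | COc1ccc([C@@H](O)[C@@H](C)Oc2ccc([C@H]3O[C@@H](c4ccc(O[C@@H](C)[C@@H](O)c5ccc(OC)c(OC)c5)c(OC)c4)[C@H](C)[C@H]3C)cc2OC)cc1OC | target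

Total step count: 21.
Longest linear sequence: 20 steps (steps 1–9 and 11–21, from 1 to 31).

Steps most likely to fail

Step 16. The phenoxyl radical may couple at the open position ortho to the phenol faster than it goes on to the quinone methide. The quinone methide may also tautomerise to the styrene by loss of C4–H, or the cyclised phenol may be oxidised again. The fallback changes the substrate by a removable blocking group; it sets out from 23 and comes back at 25. NBS (1 equiv, CH2Cl2, low temperature) should brominate the free guaiacyl ring ortho to the hydroxyl and give the 5-bromoguaiacyl open-chain phenol F1. This 2,6-disubstituted phenol has no free ortho position for coupling, so Ag2O should take it through the bromo quinone methide F2 to the bromo core phenol F3. Hydrogenolysis of the C–Br bond (H2, Pd/C, Et3N, EtOAc, the amine holding back cleavage of the benzylic ring C–O bonds) should then give 25.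

Step 14. The facial selectivity may be poor if arene or ether oxygens occupy the rhodium in place of the hydroxyl, and the double bond may migrate into conjugation with ArB before it is reduced. The fallback replaces chelate control by steric control; it sets out from 20 and comes back at 22. 9-BBN should add to the silyl ether 20 with C3–H eclipsing the double bond and the borane anti to the CH(OTES)ArA group, which places hydrogen on the same face of C4 and gives the B-alkyl-9-BBN adduct F4. Oxidation (NaOH, H2O2) gives the primary alcohol F5, TsCl/pyridine gives the tosylate F6, and LiEt3BH reduces it to the saturated triethylsilyl ether F7. HF·pyridine, as in step 13, then gives 22.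

Step 12. The hindered, readily enolised benzyl ketone may be methylenated slowly, the new double bond may move into conjugation on heating, and Wurtz coupling in the making of 18 may starve step 11. The fallback builds the same alkene by cross-coupling; it sets out from 15 and 17 and comes back at 20. MeMgBr on 15 gives the methyl ketone F8. Kinetic enolisation on the methyl side and triflation (KN(SiMe3)2, PhNTf2, THF, −78 °C) give the terminal enol triflate F9. Negishi coupling (Pd(PPh3)4, THF) with the benzylzinc chloride F10, made from 17 with Zn and LiCl, should give 20.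

Further compounds
F1 | step 16 | 5-bromoguaiacyl open-chain phenol, 23 with Br ortho to the phenol | COc1ccc([C@@H](O[Si](C)(C)C(C)(C)C)[C@@H](C)Oc2ccc([C@@H](O)[C@H](C)[C@@H](C)Cc3cc(Br)c(O)c(OC)c3)cc2OC)cc1OC
F2 | step 16 | bromo quinone methide | COc1ccc([C@@H](O[Si](C)(C)C(C)(C)C)[C@@H](C)Oc2ccc([C@@H](O)[C@H](C)[C@@H](C)C=C3C=C(Br)C(=O)C(OC)=C3)cc2OC)cc1OC
F3 | step 16 | bromo core phenol, 25 with Br ortho to the phenol | COc1ccc([C@@H](O[Si](C)(C)C(C)(C)C)[C@@H](C)Oc2ccc([C@H]3O[C@@H](c4cc(Br)c(O)c(OC)c4)[C@H](C)[C@H]3C)cc2OC)cc1OC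
F4 | step 14 | B-alkyl-9-BBN adduct of 20 | COc1ccc([C@@H](O[Si](C)(C)C(C)(C)C)[C@@H](C)Oc2ccc([C@@H](O[Si](CC)(CC)CC)[C@H](C)[C@@H](CB5C6CCCC5CCC6)Cc3ccc(OCc4ccccc4)c(OC)c3)cc2OC)cc1OC
F5 | step 14 | primary alcohol, C4 bearing CH2OH | COc1ccc([C@@H](O[Si](C)(C)C(C)(C)C)[C@@H](C)Oc2ccc([C@@H](O[Si](CC)(CC)CC)[C@H](C)[C@@H](CO)Cc3ccc(OCc4ccccc4)c(OC)c3)cc2OC)cc1OC
F6 | step 14 | tosylate of F5 | COc1ccc([C@@H](O[Si](C)(C)C(C)(C)C)[C@@H](C)Oc2ccc([C@@H](O[Si](CC)(CC)CC)[C@H](C)[C@@H](COS(=O)(=O)c5ccc(C)cc5)Cc3ccc(OCc4ccccc4)c(OC)c3)cc2OC)cc1OC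
F7 | step 14 | saturated triethylsilyl ether, TES ether of 22 | COc1ccc([C@@H](O[Si](C)(C)C(C)(C)C)[C@@H](C)Oc2ccc([C@@H](O[Si](CC)(CC)CC)[C@H](C)[C@@H](C)Cc3ccc(OCc4ccccc4)c(OC)c3)cc2OC)cc1OC
F8 | step 12 | methyl ketone (3S,4S)-4-ArA-3-methyl-4-(triethylsilyloxy)butan-2-one | COc1ccc([C@@H](O[Si](C)(C)C(C)(C)C)[C@@H](C)Oc2ccc([C@@H](O[Si](CC)(CC)CC)[C@H](C)C(C)=O)cc2OC)cc1OC
F9 | step 12 | terminal enol triflate of F8 | COc1ccc([C@@H](O[Si](C)(C)C(C)(C)C)[C@@H](C)Oc2ccc([C@@H](O[Si](CC)(CC)CC)[C@H](C)C(=C)OS(=O)(=O)C(F)(F)F)cc2OC)cc1OC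
F10 | step 12 | 4-benzyloxy-3-methoxybenzylzinc chloride | COc1cc(C[Zn]Cl)ccc1OCc1ccccc1
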